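No rate constant is given for this pair, so I read what I need from the two earlier runs.

| setting | Tuesday's | Thursday's | south | south-west | south-east |
|---|---|---|---|---|---|
| substrate | 0.020 M | 0.020 M | 0.020 M | 0.020 M | 0.020 M (fed, over 20 h) |
| reagent | 1 equiv | 2 equiv | 1.00 equiv | 1.00 equiv (fed, over 20 h) | 1.00 equiv |
| remark | run made earlier | run made earlier | everything together at the start | all else is in the flask from the start; the feed brings no volume worth counting | all else is in the flask from the start; the feed brings no volume worth counting |
| time |  |  | 25 h | 25 h | 25 h |

- Tuesday's (time / h: target / %, substrate / %): 2.00: 14, 82; 4.00: 26, 71; 6.00: 29, 58; 8.00: 37, 52; 10.0: 39, 47; 12.0: 47, 41; 15.0: 49, 37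
- Thursday's (time / h: target / %, substrate / %): 0.417: 5, 91; 1.00: 9, 87; 2.00: 19, 74; 3.00: 25, 63; 5.00: 37, 51; 6.00: 41, 47; 8.00: 46, 39

(scatter of a reading: 1.5 percentage points)



* which flask leads in amount of target, in percent of the substrate charged ("all alike" within 1.5 percentage points) (south / south-west / south-east / all alike)
* how much target is there at the end, in percent of the substrate charged: south
* how much target is there at the end, in percent of the substrate charged: south-west
* how much target is there at the end, in percent of the substrate charged: south-east

At the last readings, target per substrate consumed is 77.8% in Tuesday's run and 75.4% in Thursday's, although Thursday's has twice the reagent. Their mean is 76.6%. I call this the target share, target formed per substrate consumed, and I take it that each setting moves conversion while the share stays.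

South is my zero of the scale: equal amounts, all present at the start, so c(substrate) and c(reagent) stay equal. In Tuesday's run, the reciprocal of the fraction left, less one, grows by 0.114 h⁻¹. That reading gives 26.1% substrate left in south at 25 h, so my target is 56.6%.

Over the first 2.00 h, the substrate consumed with doubled reagent reads as a reagent order of 0.531. Tuesday's second-order reckoning then leaves a substrate order of 1.47.

| Setting turned from south | Concentration starting at zero | Order read |
|---|---|---|
| reagent fed (south-west) | c(reagent) | 0.531 |
| substrate fed (south-east) | c(substrate) | 1.47 |

Each feed starts its species at zero, and substrate carries the higher order, so by hand I put south first, then south-west, then south-east.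

The forecast gives south the lead, with 57%, 50% and 44% for south, south-west and south-east, holding that “feeding changes only conversion”.

South leads with 55.5%, against 48.7% in south-west and 43.4% in south-east.

substrate + reagent → target, rate k1*[substrate]^1.5*[reagent]^0.5 (k = 0.00160 M⁻¹ s⁻¹); target ⇌ isomer of the product (K = 0.340, k = 1.30 × 10⁻⁴ s⁻¹) In south-east, target and the isomer of the product relax by their own step, both ways together, with a half-life of 0.376 h, short against 25 h. The target share on the 42.2% substrate left in south-east gives 44.3%.

A neighbour of south-east with 0.600 equiv of reagent, here the limiting reagent, ends with 53.0% substrate, so the target share gives 36.0%. The computed target there is 35.3%.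

(The earlier runs and the new flask are simulated for an exercise, and the scatter is random.)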